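The plan rests on cutting C1–CH3 and C5–C6. It exploits the run of three adjacent stereocentres C1, C5 and C6. This run lies where the five-membered and seven-membered rings meet and sits next to C4, a carbinol carbon that can start as a ketone. In one flask a methyl cuprate adds to the β-carbon of an enantiopure cyclopentenone and the enolate captures an aldehyde. Two skeletal bonds and three stereocentres arise under control of the purchased C2–O centre; no ring forms. The precursor is (S)-3-allyl-4-silyloxycyclopent-2-enone. Its allyl arm and the ketal-masked methyl ketone of the aldehyde later close C8=C9 by ring-closing metathesis.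

Key step: step 4

Remark on atom labels: C1 = quaternary ring-fusion carbon (CH3), C2 = CH–O, C3 = CH2, C4 = C(OH)(i-Pr) and C5 = ring-fusion CH make up the five-membered ring. C6 = CH–O, C7 = CH2, C8(CH3)=C9 and C10 = CH2 complete the seven-membered ring with C1 and C5. The same labels are used for all intermediates. The target is (1R,2S,4R,5S,6S) with a trans ring fusion. C1–CH3 and C4–OH lie on one face; C2–O, H5, C6–O and the isopropyl group lie on the other. The C5/C6 pair is the anti aldol relationship.

Remark on the chemistry (assumption): the (S)-enantiomer of the silyloxycyclopentenone, the ketal ester (a commercial flavour compound) and isomerically pure angelic acid are taken as purchasable.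

Step 1
Reactants: 1 (S)-4-(tert-butyldimethylsilyloxy)cyclopent-2-en-1-one; 2 allylmagnesium bromide
Product: 4 (3S,4S)-3-allyl-4-(tert-butyldimethylsilyloxy)-1-(trimethylsilyloxy)cyclopent-1-ene (allyl trans to OTBS), via allylcopper 3 (not isolated)
Conditions: 2, CuBr·SMe2, THF, −78 °C; Me3SiCl, then 1, −78 °C; aq. NaHCO3
Reagents that add atoms: chlorotrimethylsilane, C[Si](C)(C)Cl
Why: Copper-mediated conjugate allylation, in which the monoorganocopper species adds 1,4 rather than 1,2 because Me3SiCl silylates the copper–enone complex as it forms, the allyl group enters C1 anti to the C2 silyloxy group (a centre erased in step 2), and O-silylation locks the enol double bond at C4=C5 so that the C2 silyloxy group cannot be eliminated.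

Step 2
Reactants: 4 (3S,4S)-3-allyl-4-(tert-butyldimethylsilyloxy)-1-(trimethylsilyloxy)cyclopent-1-ene
Product: 5 (S)-3-allyl-4-(tert-butyldimethylsilyloxy)cyclopent-2-en-1-one
Conditions: Pd(OAc)2 (1.05 equiv), MeCN, rt
Reagents that add atoms: none
Why: Saegusa–Ito oxidation, in which divalent palladium replaces silicon and binds C5 on the face anti to the allyl group and hence syn to the C1–H bond, β-hydride elimination restores the enone with the allyl arm on the β-carbon and releases zerovalent palladium, C2 is not touched, and the neutral medium should keep the skipped diene out of conjugation.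

Step 3
Reactants: 6 ethyl 2-(2-methyl-1,3-dioxolan-2-yl)acetate
Product: 7 2-(2-methyl-1,3-dioxolan-2-yl)acetaldehyde
Conditions: i-Bu2AlH (1.05 equiv), CH2Cl2, −78 °C; aq. potassium sodium tartrate
Reagents that add atoms: none
Why: Partial reduction of an ester, which stops at the aldehyde because the tetrahedral adduct of hydride delivery survives at −78 °C until the quench, while the ketal is inert to hydride.

Step 4
Reactants: 5 (S)-3-allyl-4-(tert-butyldimethylsilyloxy)cyclopent-2-en-1-one; 7 2-(2-methyl-1,3-dioxolan-2-yl)acetaldehyde; 8 methyllithium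
Product: 12 (2S,3R,4S)-3-allyl-4-(tert-butyldimethylsilyloxy)-2-[(1S)-1-hydroxy-2-(2-methyl-1,3-dioxolan-2-yl)ethyl]-3-methylcyclopentan-1-one, via lithium dimethylcuprate 9 (not isolated), via lithium enolate 10 (not isolated), via chlorozinc enolate 11 (not isolated)
Conditions: 8 (2.4 equiv), CuI (1.2 equiv), Et2O, 0 °C; 5, −40 → 0 °C; ZnCl2 (1 M in Et2O, 1.5 equiv), −78 °C; 7 (2 equiv), −78 °C; aq. NH4Cl
Reagents that add atoms: none
Why: Me2CuLi forms a π-complex with the enone, oxidative addition gives a β-cuprio enolate of trivalent copper and reductive elimination forges C1–CH3, after which ZnCl2 turns the lithium enolate into a less basic zinc enolate that adds to the aldehyde through a closed Zimmerman–Traxler chair and forges C5–C6. The closest known reaction type is the tandem organocuprate conjugate addition–aldol trapping (three-component coupling) established for 4-silyloxycyclopent-2-enones, applied here to a β-substituted member of that class. Both new bonds are exocyclic, so no ring is formed and no mode of closure applies. C1 is controlled by the C2 silyloxy group, which sends methyl to the opposite face; C5 is controlled by the new quaternary centre together with that silyloxy group, since the aldehyde reaches the enolate from the face that carries only the small methyl group and ends trans to the allyl arm; C6 is controlled by the fixed E geometry of the cyclic enolate, which in the chair places the aldehyde residue equatorial and gives the anti aldol (6S). The step needs 1,4-addition rather than 1,2-addition or removal of the doubly activated C10 protons, which the soft and weakly basic cuprate in Et2O secures, and it needs an enolate that stays at C4=C5, which the lack of a proton source, the cold trapping and the zinc counter-ion secure, so that the C2 silyloxy group is not lost by β-elimination and the aldol does not revert. No BF3·OEt2 or other strong Lewis acid is added, because it would attack the dioxolane and replace the chair by an open transition state.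

Step 5
Reactants: 12 (2S,3R,4S)-3-allyl-4-(tert-butyldimethylsilyloxy)-2-[(1S)-1-hydroxy-2-(2-methyl-1,3-dioxolan-2-yl)ethyl]-3-methylcyclopentan-1-one
Product: 13 (2S,3R,4S)-3-allyl-4-(tert-butyldimethylsilyloxy)-2-[(1S)-1-(tert-butyldimethylsilyloxy)-2-(2-methyl-1,3-dioxolan-2-yl)ethyl]-3-methylcyclopentan-1-one
Conditions: t-BuMe2SiOTf, 2,6-lutidine, CH2Cl2, −78 → 0 °C
Reagents that add atoms: tert-butyldimethylsilyl triflate, CC(C)(C)[Si](C)(C)OS(=O)(=O)C(F)(F)F
Why: Silyl ether formation with a silyl triflate and a hindered pyridine base, which is fast in the cold and too weakly basic to cause retro-aldol cleavage, epimerisation at C5 or β-elimination, and which masks the C6 oxygen with the same group as C2 so that both can be removed together.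

Step 6
Reactants: 13 (2S,3R,4S)-3-allyl-4-(tert-butyldimethylsilyloxy)-2-[(1S)-1-(tert-butyldimethylsilyloxy)-2-(2-methyl-1,3-dioxolan-2-yl)ethyl]-3-methylcyclopentan-1-one; 14 isopropylmagnesium chloride
Product: 16 (1R,2S,3R,4S)-3-allyl-4-(tert-butyldimethylsilyloxy)-2-[(1S)-1-(tert-butyldimethylsilyloxy)-2-(2-methyl-1,3-dioxolan-2-yl)ethyl]-3-methyl-1-(propan-2-yl)cyclopentan-1-ol, via isopropylcerium dichloride 15 (not isolated)
Conditions: 14 (3 equiv), CeCl3 (anhydrous, 3 equiv), THF, −78 °C; 13, −78 → −40 °C; aq. NH4Cl
Reagents that add atoms: none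
Why: Organocerium 1,2-addition, in which the oxophilic and weakly basic reagent adds to an easily enolised ketone where a magnesium or lithium reagent would enolise it (and so expel the C2 or C6 silyloxy group) or reduce it, and which should attack C4 from the face opposite to the bulky C5 side chain and the C1 methyl group, placing isopropyl cis to H5 and the new hydroxyl cis to the side chain (4R).

Step 7
Reactants: 16 (1R,2S,3R,4S)-3-allyl-4-(tert-butyldimethylsilyloxy)-2-[(1S)-1-(tert-butyldimethylsilyloxy)-2-(2-methyl-1,3-dioxolan-2-yl)ethyl]-3-methyl-1-(propan-2-yl)cyclopentan-1-ol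
Product: 17 (1R,2S,3R,4S)-3-allyl-4-(tert-butyldimethylsilyloxy)-2-[(1S)-1-(tert-butyldimethylsilyloxy)-3-oxobutyl]-3-methyl-1-(propan-2-yl)cyclopentan-1-ol
Conditions: pyridinium p-toluenesulfonate (cat.), acetone–H2O, 50 °C
Reagents that add atoms: water, O
Why: Mild acid-catalysed ketal hydrolysis, which cleaves the dioxolane of a methyl ketone while secondary TBS ethers, the tertiary alcohol and the terminal alkene stay intact and no stereocentre is involved.

Step 8
Reactants: 17 (1R,2S,3R,4S)-3-allyl-4-(tert-butyldimethylsilyloxy)-2-[(1S)-1-(tert-butyldimethylsilyloxy)-3-oxobutyl]-3-methyl-1-(propan-2-yl)cyclopentan-1-ol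
Product: 18 (1R,2S,3R,4S)-3-allyl-4-(tert-butyldimethylsilyloxy)-2-[(1S)-1-(tert-butyldimethylsilyloxy)-3-methylbut-3-en-1-yl]-3-methyl-1-(propan-2-yl)cyclopentan-1-ol
Conditions: Ph3PCH3Br (4 equiv), KN(SiMe3)2 (3.8 equiv), THF, 0 °C; 17, 0 °C → rt
Reagents that add atoms: methyltriphenylphosphonium bromide, C[P+](c1ccccc1)(c1ccccc1)c1ccccc1.[Br-]
Why: Wittig methylenation, in which the unhindered methyl ketone should react with the non-stabilised ylide faster than it is enolised, the excess of ylide covers the free C4 hydroxyl and draws any cyclic hemiketal back to the open keto form, and no stereocentre is touched.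

Step 9
Reactants: 18 (1R,2S,3R,4S)-3-allyl-4-(tert-butyldimethylsilyloxy)-2-[(1S)-1-(tert-butyldimethylsilyloxy)-3-methylbut-3-en-1-yl]-3-methyl-1-(propan-2-yl)cyclopentan-1-ol
Product: 19 (1R,2S,4R,5S,6S)-2,6-bis(tert-butyldimethylsilyloxy)dauc-8-en-4-ol (trans-fused bicyclo[5.3.0]decene, labels as in the remark)
Conditions: second-generation Grubbs catalyst RuCl2(=CHPh)(PCy3)(H2IMes) (5 mol %), CH2Cl2 (2 mM), reflux
Reagents that add atoms: none
Why: Ring-closing metathesis, in which the ruthenium carbene loads on the monosubstituted allyl alkene and closes on the 1,1-disubstituted alkene with loss of ethylene, a familiar entry to trisubstituted cycloheptenes of hydroazulenes that tolerates silyl ethers and a free tertiary alcohol, with the alkene geometry enforced by ring size and the trans fusion already fixed at C1 and C5.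

Step 10
Reactants: 19 (1R,2S,4R,5S,6S)-2,6-bis(tert-butyldimethylsilyloxy)dauc-8-en-4-ol
Product: 20 (1R,2S,4R,5S,6S)-dauc-8-ene-2,4,6-triol
Conditions: Bu4NF (5 equiv), THF, rt → 50 °C
Reagents that add atoms: none
Why: Fluoride-induced desilylation, driven by the strength of the Si–F bond, should remove both secondary silyl ethers in one operation from a substrate that holds no base-sensitive group.

Step 11
Reactants: 20 (1R,2S,4R,5S,6S)-dauc-8-ene-2,4,6-triol; 21 angelic acid, (Z)-2-methylbut-2-enoic acid
Product: 23 (1R,2S,4R,5S,6S)-2,6-bis(angeloyloxy)dauc-8-en-4-ol (CNP0303897.1), via mixed anhydride 22 (not isolated)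
Conditions: 21 (6 equiv), 2,4,6-Cl3C6H2COCl (6 equiv), Et3N, toluene, rt; then 20, 80 °C
Reagents that add atoms: none
Why: Yamaguchi-type esterification through the mixed anhydride without a nucleophilic amine catalyst, the variant known to transfer the angeloyl group without Z-to-E isomerisation to the tiglate, in which the secondary hydroxyls at C2 and C6 are acylated and the hindered tertiary C4 hydroxyl stays free.

Compound list
1 | (S)-4-(tert-butyldimethylsilyloxy)cyclopent-2-en-1-one | O=C1C[C@H](O[Si](C)(C)C(C)(C)C)C=C1 | starting material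
2 | allylmagnesium bromide | C=CC[Mg]Br | starting material
3 | allylcopper (C3H5Cu) | C=CC[Cu] | intermediate
4 | (3S,4S)-3-allyl-4-(tert-butyldimethylsilyloxy)-1-(trimethylsilyloxy)cyclopent-1-ene | C[Si](C)(C)OC1=C[C@H](CC=C)[C@@H](O[Si](C)(C)C(C)(C)C)C1 | intermediate
5 | (S)-3-allyl-4-(tert-butyldimethylsilyloxy)cyclopent-2-en-1-one | C=CCC1=CC(=O)C[C@@H]1O[Si](C)(C)C(C)(C)C | intermediate
6 | ethyl 2-(2-methyl-1,3-dioxolan-2-yl)acetate | CCOC(=O)CC1(C)OCCO1 | starting material
7 | 2-(2-methyl-1,3-dioxolan-2-yl)acetaldehyde | CC1(CC=O)OCCO1 | intermediate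
8 | methyllithium | [Li]C | starting material
9 | lithium dimethylcuprate Me2CuLi | [Li+].C[Cu-]C | intermediate
10 | lithium (3R,4S)-3-allyl-4-(tert-butyldimethylsilyloxy)-3-methylcyclopent-1-en-1-olate | [Li+].[O-]C1=C[C@@](C)(CC=C)[C@@H](O[Si](C)(C)C(C)(C)C)C1 | intermediate
11 | chlorozinc (3R,4S)-3-allyl-4-(tert-butyldimethylsilyloxy)-3-methylcyclopent-1-en-1-olate | Cl[Zn]OC1=C[C@@](C)(CC=C)[C@@H](O[Si](C)(C)C(C)(C)C)C1 | intermediate
12 | (2S,3R,4S)-3-allyl-4-(tert-butyldimethylsilyloxy)-2-[(1S)-1-hydroxy-2-(2-methyl-1,3-dioxolan-2-yl)ethyl]-3-methylcyclopentan-1-one | O[C@@H](CC1(C)OCCO1)[C@H]1C(=O)C[C@H](O[Si](C)(C)C(C)(C)C)[C@]1(C)CC=C | intermediate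
13 | (2S,3R,4S)-3-allyl-4-(tert-butyldimethylsilyloxy)-2-[(1S)-1-(tert-butyldimethylsilyloxy)-2-(2-methyl-1,3-dioxolan-2-yl)ethyl]-3-methylcyclopentan-1-one | CC(C)(C)[Si](C)(C)O[C@@H](CC1(C)OCCO1)[C@H]1C(=O)C[C@H](O[Si](C)(C)C(C)(C)C)[C@]1(C)CC=C | intermediate
14 | isopropylmagnesium chloride | CC(C)[Mg]Cl | starting material
15 | isopropylcerium dichloride i-PrCeCl2 | CC(C)[Ce](Cl)Cl | intermediate
16 | (1R,2S,3R,4S)-3-allyl-4-(tert-butyldimethylsilyloxy)-2-[(1S)-1-(tert-butyldimethylsilyloxy)-2-(2-methyl-1,3-dioxolan-2-yl)ethyl]-3-methyl-1-(propan-2-yl)cyclopentan-1-ol | CC(C)(C)[Si](C)(C)O[C@@H](CC1(C)OCCO1)[C@H]1[C@](O)(C(C)C)C[C@H](O[Si](C)(C)C(C)(C)C)[C@]1(C)CC=C | intermediate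
17 | (1R,2S,3R,4S)-3-allyl-4-(tert-butyldimethylsilyloxy)-2-[(1S)-1-(tert-butyldimethylsilyloxy)-3-oxobutyl]-3-methyl-1-(propan-2-yl)cyclopentan-1-ol | CC(C)(C)[Si](C)(C)O[C@@H](CC(C)=O)[C@H]1[C@](O)(C(C)C)C[C@H](O[Si](C)(C)C(C)(C)C)[C@]1(C)CC=C | intermediate
18 | (1R,2S,3R,4S)-3-allyl-4-(tert-butyldimethylsilyloxy)-2-[(1S)-1-(tert-butyldimethylsilyloxy)-3-methylbut-3-en-1-yl]-3-methyl-1-(propan-2-yl)cyclopentan-1-ol | CC(C)(C)[Si](C)(C)O[C@@H](CC(C)=C)[C@H]1[C@](O)(C(C)C)C[C@H](O[Si](C)(C)C(C)(C)C)[C@]1(C)CC=C | intermediate
19 | (1R,2S,4R,5S,6S)-2,6-bis(tert-butyldimethylsilyloxy)dauc-8-en-4-ol | CC(C)(C)[Si](C)(C)O[C@H]1CC(C)=CC[C@@]2(C)[C@@H](O[Si](C)(C)C(C)(C)C)C[C@@](O)(C(C)C)[C@H]12 | intermediate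
20 | (1R,2S,4R,5S,6S)-dauc-8-ene-2,4,6-triol | O[C@H]1CC(C)=CC[C@@]2(C)[C@@H](O)C[C@@](O)(C(C)C)[C@H]12 | intermediate
21 | angelic acid, (Z)-2-methylbut-2-enoic acid | C/C=C(/C)C(=O)O | starting material
22 | (Z)-2-methylbut-2-enoic 2,4,6-trichlorobenzoic anhydride | C/C=C(/C)C(=O)OC(=O)c1c(Cl)cc(Cl)cc1Cl | intermediate
23 | (1R,2S,4R,5S,6S)-2,6-bis(angeloyloxy)dauc-8-en-4-ol (CNP0303897.1) | C/C=C(/C)C(=O)O[C@H]1CC(C)=CC[C@@]2(C)[C@@H](OC(=O)/C(C)=C\C)C[C@@](O)(C(C)C)[C@H]12 | target

Total step count: 11.
Longest linear sequence: 10 steps (steps 1, 2 and 4 to 11; step 3 is a one-step branch).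

Steps most likely to fail

**Step 4.**
- What may go wrong: methyl transfer to the fully substituted β-carbon may be slow at the temperatures at which the enolate keeps its position. Removal of a C10 proton, migration of the enolate with loss of the C2 silyloxy group, and an aldol of low face selectivity in the presence of copper salts could then compete.
- Fallback: the two bond formations are separated, setting out from 5.
- Me2CuLi is used together with Me3SiCl in THF at −78 °C. This accelerates the conjugate addition and captures the adduct as the isolable silyl enol ether (3R,4S)-3-allyl-4-(tert-butyldimethylsilyloxy)-3-methyl-1-(trimethylsilyloxy)cyclopent-1-ene F1.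
- After the copper salts are removed, MeLi in Et2O at 0 °C cleaves the O–Si bond and regenerates the regiodefined, copper-free enolate.
- The route is rejoined at 10 and continues with ZnCl2 and 7 as before.

**Step 6.**
- What may go wrong: the ketone carries a β-silyloxy group on each side, so enolisation would expel one of them. Hydride transfer could replace carbon transfer, the crowded carbonyl group could react sluggishly, or attack could come from the wrong face.
- Fallback: the addition is run on the unprotected aldol, setting out from 12.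
- The first equivalent of i-PrCeCl2 turns the C6 hydroxyl into a cerium alkoxide. This alkoxide cannot act as a leaving group, and it ties C6–O to the C4 carbonyl oxygen in a six-membered chelate that activates the carbonyl group.
- A further equivalent then adds from the face away from the C5–C6 bond. This should give (1R,2S,3R,4S)-3-allyl-4-(tert-butyldimethylsilyloxy)-2-[(1S)-1-hydroxy-2-(2-methyl-1,3-dioxolan-2-yl)ethyl]-3-methyl-1-(propan-2-yl)cyclopentan-1-ol F2.
- Selective silylation of the secondary C6 hydroxyl (t-BuMe2SiOTf, 2,6-lutidine, −78 °C) comes back to the route at 16 with the same step count.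

**Step 11.**
- What may go wrong: acylation of the neopentyl-type C2 hydroxyl may stay incomplete at temperatures below those at which the angelate begins to isomerise to the tiglate.
- Fallback: the Z double bonds are built after esterification, setting out from 20.
- Carbodiimide coupling (dicyclohexylcarbodiimide, DMAP) with 2-[bis(2,2,2-trifluoroethoxy)phosphoryl]propanoic acid has no alkene to isomerise. It should give (1R,2S,4R,5S,6S)-4-hydroxydauc-8-ene-2,6-diyl bis{2-[bis(2,2,2-trifluoroethoxy)phosphoryl]propanoate} F3, whose configuration at the phosphonate-bearing carbons is irrelevant.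
- A double Still–Gennari olefination with acetaldehyde (KN(SiMe3)2, 18-crown-6, THF, −78 °C) then installs both Z-trisubstituted alkenes and arrives at 23.

Further compounds
F1 | step 4 | (3R,4S)-3-allyl-4-(tert-butyldimethylsilyloxy)-3-methyl-1-(trimethylsilyloxy)cyclopent-1-ene | C[Si](C)(C)OC1=C[C@@](C)(CC=C)[C@@H](O[Si](C)(C)C(C)(C)C)C1
F2 | step 6 | (1R,2S,3R,4S)-3-allyl-4-(tert-butyldimethylsilyloxy)-2-[(1S)-1-hydroxy-2-(2-methyl-1,3-dioxolan-2-yl)ethyl]-3-methyl-1-(propan-2-yl)cyclopentan-1-ol | O[C@@H](CC1(C)OCCO1)[C@H]1[C@](O)(C(C)C)C[C@H](O[Si](C)(C)C(C)(C)C)[C@]1(C)CC=C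
F3 | step 11 | (1R,2S,4R,5S,6S)-4-hydroxydauc-8-ene-2,6-diyl bis{2-[bis(2,2,2-trifluoroethoxy)phosphoryl]propanoate} | CC(C(=O)O[C@H]1CC(C)=CC[C@@]2(C)[C@@H](OC(=O)C(C)P(=O)(OCC(F)(F)F)OCC(F)(F)F)C[C@@](O)(C(C)C)[C@H]12)P(=O)(OCC(F)(F)F)OCC(F)(F)F
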